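## Structural features

The target is a coumestan, a 6H-benzofuro[3,2-c]chromen-6-one. Ring A (C1 to C4a) is fused to a 2-pyranone (O5, C6), which shares the C6a–C11a bond with a furan (O11) fused to ring D (C6b to C10a). A fifth ring, the 2,2-dimethyl-3,4-dihydro-2H-pyran ring E, is annulated to ring A with its oxygen on C1 and its benzylic CH2 on C2. There is no stereocentre and four of the five rings form one planar π system, so the difficulty is purely regiochemical. Ring A is a phloroglucinol whose three oxygens each have a different partner (C1–O in ring E, C3–OMe, C4a–O in the lactone), and only C4 carries hydrogen. Built from a phenol, this pattern would require three similar hydroxyl groups and the two nucleophilic carbons C2 and C4 to be told apart. Sensitive points are the lactone (opened by hydroxide, alkoxide or amines), the free C9 phenol, the tertiary alkyl aryl ether of ring E (strong Lewis acids) and the benzylic CH2 groups of ring E (hydride-abstracting oxidants). The key step exploits the fact that C4 is bonded to C4a, the carbon carrying the lactone oxygen: C4 can be the methyl group of a 6-methyl-2-pyranone, acidified through the ring by the lactone carbonyl. C3 can then be an ester carbon and C1–C2 the enol ether double bond of a finished ring E, so that forming the single C3–C4 bond closes ring A with every oxygen placed by connectivity.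

## Logic of the disconnections

19 ⇒ 18. The O–CH2Ph bond on the C9 oxygen is cut last. The C9 phenol must stay masked through a metalation, a strong-base step and an O-methylation, and a benzyl ether is removed by hydrogenolysis without touching the lactone, the methyl ether or ring E. The forward step only requires that 18 holds no other reducible group.

18 ⇒ 17. The O–CH3 bond at C3 is cut. The C3 hydroxyl is the only free OH of 17, because it is the oxygen created by the ring closure, so methylation cannot reach a wrong oxygen. The forward step needs a base too weak to open the lactone.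

17 ⇒ 15. The C3–C4 bond is cut and C3 returns to the ester oxidation level, which opens ring A. The pentacycle becomes a benzofuro-fused methylpyranone carrying a dihydropyran ester, and the three oxygens of ring A become a lactone oxygen, an ester carbonyl and an enol ether oxygen. The forward step demands selective deprotonation of the pyranone methyl group, intramolecular acylation in preference to attack on the lactone, and more than two equivalents of base.

15 ⇒ 14. The O–CMe2 bond of ring E is cut, giving an open-chain prenylated β-keto ester. The forward step must add the ketone oxygen (not the ester oxygen) to the alkene in the Markovnikov sense under acid that spares the benzyl ether and the enol lactone.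

14 ⇒ 12 + 13. The bond between the α-carbon (future C2) and the allylic CH2 is cut. This is an ordinary enolate alkylation, which must be C-selective and stop at monoalkylation.

12 ⇒ 9 + 10 + CO. The C11b–C1 and C1–C2 bonds are cut together. C1, C2 and C3 are thereby introduced in one operation onto a halide. The forward step needs CO insertion at a hindered vinyl–palladium centre and acylation of a soft malonate enolate that does not attack the pyranone.

9 ⇒ 8. The O5–C4a bond and the C11b–I bond are cut. The pyranone and its halogen handle arise together from an alkyne and the neighbouring ester. The forward step requires 6-endo-dig closure and an electrophile that prefers the alkyne to the benzyloxy-activated ring.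

8 ⇒ 6 + 7. The C11a–C11b bond (sp2–sp) is cut, leading to a 2-iodobenzofuran ester and propyne. The forward coupling is routine.

6 ⇒ 4. The C11a–I bond is cut. The forward step needs metalation at furan C2 only, which the adjacent ester and ring oxygen direct.

4 ⇒ 1 + 2. The C6a–C11a and C6a–C6b bonds and the O11–C11a bond are cut. The whole benzofuran-3-carboxylate (ring D, furan, C6 carboxyl) comes in one step from a commercial salicylaldehyde and a diazo ester. The forward step requires aryl migration in preference to hydride migration, and dehydration without loss of the benzyl ether.

## Other disconnections considered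

Alternative 1: The cut runs through the furan ring at the pterocarpan oxidation level. C6a–C6b and O11–C11a are disconnected, giving the ring-E-fused 7-methoxy-2H-chromene A2 and 5-(benzyloxy)-2-iodophenol A3.
- Forward step: Pd(OAc)2 and Ag2CO3 would effect a Heck oxyarylation (aryl transfer to C6a, capture of the benzylic palladium at C11a by the phenol oxygen) to the cis-fused pterocarpan A1. A1 would then be dehydrogenated and oxidized at C6 to 18 and debenzylated to 19.
- In favour: two bonds and the complete ring system arise in one convergent step, and the reaction type is established for chromenes and ortho-iodophenols. The cis fusion follows from syn carbopalladation, though it is of no consequence here.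
- Against: A2 already holds the full substitution pattern of ring A, so the differentiation of the phloroglucinol oxygens and of C2 against C4 is only moved into the synthesis of A2. Two stereocentres are made and then destroyed. The passage from A1 to the lactone needs two oxidation levels at C6 with oxidants that can also attack the benzylic CH2 of ring E.
- Comparison: on mechanism the alternative is the better, since its key step is a known reaction class and step 8 is not. On convergence and longest linear sequence it is at least the equal. On structural control the chosen plan is ahead, since it places every ring A oxygen by connectivity and needs no oxidation once the skeleton is complete.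

Alternative 2: The O11–C10a bond is cut and ring D is taken back to a cyclohexenone. The furan would arise by Paal–Knorr cyclodehydration of the 1,4-diketone A5 (ring A aryl ketone at C11a, vinylogous-ester carbonyl at C10a, ester on C6a).
- Forward step: anhydrous p-toluenesulfonic acid would give the 4,5-dihydrobenzofuran A4. Dehydrogenation of ring D, hydrogenolysis of both benzyl ethers and lactonization of the freed C4a phenol on the C6 ester would lead to 19.
- In favour: the Paal–Knorr reaction is dependable, the furan regiochemistry and the position of the C9 oxygen follow from connectivity, and the last lactonization is trivial.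
- Against: the aryl ketone half of A5 is again a fully differentiated phloroglucinol to be made by classical phenol chemistry. A5 must be assembled by alkylating a hindered aroylacetate with an α'-halogenated 3-alkoxycyclohexenone, which is prone to elimination. The benzyl enol ether is acid-labile, and the late dehydrogenation again exposes the benzylic CH2 groups of ring E to an oxidant.
- Comparison: the key step is equal to or better than step 8 in mechanistic certainty. In control of the ring A pattern and in step count (separate aromatization, longer fragment syntheses) the alternative is the weaker.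

Alternative 3: The cut is the O5–C4a bond. The lactone oxygen is introduced last by carboxyl-directed oxidation of C4a–H in the 2-arylbenzofuran-3-carboxylic acid A7.
- Forward step: Cu(OAc)2 with dibenzoyl peroxide, or Pd(OAc)2 with PhI(OAc)2, would give the 9-O-acetyl compound A6, and mild deacetylation then gives 19.
- In favour: ring A needs only two oxygens before the key step. C1 is blocked, so C4a–H is the only ortho C–H open to the carboxyl group. The biaryl bond can come from a Suzuki coupling of a 2-halobenzofuran-3-carboxylate such as 6, so the route would be short.
- Against: the step oxidizes an electron-rich, twisted, crowded biaryl. With the copper/peroxide system an aroyloxy radical can add at the ipso carbon or abstract hydrogen from the benzylic CH2 of ring E. With divalent palladium, cyclometalation at a crowded position competes with decarboxylation. The acetate must survive liberation of the free acid, and the ring A partner still needs a regioselective functionalization next to the ring E oxygen.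
- Comparison: in step economy the alternative is the better. In site selectivity of the key step the two plans are equal, both relying on substitution and not on reagent control. In chemoselectivity the chosen plan is ahead, because its key step is redox-neutral. The oxidative lactonization is, however, a known reaction class, which step 8 is not.

Key step: step 8

Remark on the chemistry: mapping 15 onto 17 atom by atom (methyl → C4, ester carbon → C3, enol ether carbons → C2 and C1) reproduces the oxygen pattern of 19, so the structures of the key step need no correction. The precursor is kept as the methyl ester and benzyl ether; the one design change is the use of more than two equivalents of base.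

Assumption: 1, 2, 7, 10 and 13 are taken as commercial. The benzofuran ester is carried as the ethyl ester, a spectator group lost in step 4.

## Route

Step 1
Reactants: 1 4-(benzyloxy)-2-hydroxybenzaldehyde; 2 ethyl diazoacetate
Product: 4 ethyl 6-(benzyloxy)benzofuran-3-carboxylate, via 2-hydroxy-2,3-dihydrobenzofuran lactol 3 (not isolated)
Conditions: HBF4·OEt2 (10 mol%), CH2Cl2, rt; then conc. H2SO4, 0 °C → rt
Reagents that add atoms: none
Why: Acid-catalysed addition of the diazo ester to the aldehyde with loss of N2 and 1,2-shift of the electron-rich aryl group (Roskamp-type homologation diverted to the 2-aryl-3-oxopropanoate), lactol formation with the ortho phenol and acid dehydration to the aromatic furan; the benzyloxy group para to the aldehyde carbon raises the migratory aptitude of the aryl group, and brief cold contact with H2SO4 should spare the aryl benzyl ether.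

Step 2
Reactants: 4 ethyl 6-(benzyloxy)benzofuran-3-carboxylate
Product: 6 ethyl 6-(benzyloxy)-2-iodobenzofuran-3-carboxylate, via 2-chloromagnesio ester 5 (not isolated)
Conditions: TMPMgCl·LiCl (TMP = 2,2,6,6-tetramethylpiperidide, 1.2 equiv), THF, −40 °C; then I2, −40 °C → rt
Reagents that add atoms: iodine, [I][I]
Why: Directed magnesiation with the Knochel–Hauser amide followed by iodinolysis; C2–H is the most acidic proton (next to the ring oxygen, ortho to the coordinating ester) and the hindered magnesium amide should not add to the ester at low temperature.

Step 3
Reactants: 6 ethyl 6-(benzyloxy)-2-iodobenzofuran-3-carboxylate; 7 propyne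
Product: 8 ethyl 6-(benzyloxy)-2-(prop-1-yn-1-yl)benzofuran-3-carboxylate
Conditions: Pd(PPh3)2Cl2 (3 mol%), CuI (5 mol%), Et3N, THF, propyne (excess), rt
Reagents that add atoms: none
Why: Sonogashira coupling; the C2–I bond is activated for oxidative addition by the adjacent ester, and excess propyne under inert gas suppresses alkyne homocoupling.

Step 4
Reactants: 8 ethyl 6-(benzyloxy)-2-(prop-1-yn-1-yl)benzofuran-3-carboxylate
Product: 9 7-(benzyloxy)-4-iodo-3-methyl-1H-pyrano[4,3-b]benzofuran-1-one
Conditions: ICl (1.1 equiv), CH2Cl2, −78 → 0 °C
Reagents that add atoms: iodine monochloride, ClI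
Why: Electrophilic iodocyclization (iodolactonization of an ortho-alkynyl ester): the ester carbonyl oxygen attacks the iodonium-activated alkyne at the methyl-bearing carbon (6-endo-dig; the 5-exo mode would fuse a strained second five-membered ring to the furan), and chloride dealkylates the oxocarbenium ion by SN2 attack on the ethyl group. Low temperature and only a slight excess of ICl should keep the benzyloxy-bearing ring from being iodinated.

Step 5
Reactants: 9 7-(benzyloxy)-4-iodo-3-methyl-1H-pyrano[4,3-b]benzofuran-1-one; 10 potassium methyl malonate
Product: 12 methyl 3-[7-(benzyloxy)-3-methyl-1-oxo-1H-pyrano[4,3-b]benzofuran-4-yl]-3-oxopropanoate, via aroylmalonic half-ester 11 (not isolated)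
Conditions: Pd(dba)2 (5 mol%), Xantphos (5 mol%), CO (1 atm), MgCl2, Et3N, THF, 70 °C; then 1 M HCl
Reagents that add atoms: carbon monoxide, [C-]#[O+]
Why: Palladium-catalysed carbonylative acylation of a magnesium malonate enolate (decarboxylative Claisen-type ketone synthesis): oxidative addition of zerovalent palladium into the C–I bond, CO insertion, C-acylation of the MgCl2/Et3N-derived enolate and decarboxylation of 11 on acidification. The wide-bite-angle ligand favours CO insertion over direct coupling, and the soft chelated nucleophile should not open the lactone.

Step 6
Reactants: 12 methyl 3-[7-(benzyloxy)-3-methyl-1-oxo-1H-pyrano[4,3-b]benzofuran-4-yl]-3-oxopropanoate; 13 prenyl bromide (1-bromo-3-methylbut-2-ene)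
Product: 14 methyl 2-{[7-(benzyloxy)-3-methyl-1-oxo-1H-pyrano[4,3-b]benzofuran-4-yl]carbonyl}-5-methylhex-4-enoate (racemic)
Conditions: K2CO3, acetone, rt → 40 °C
Reagents that add atoms: none
Why: SN2 C-alkylation of the β-keto ester enolate with a primary allylic bromide; carbonate in acetone favours C- over O-alkylation and one equivalent of bromide limits dialkylation. The new stereocentre is formed racemic and disappears in step 7.

Step 7
Reactants: 14 methyl 2-{[7-(benzyloxy)-3-methyl-1-oxo-1H-pyrano[4,3-b]benzofuran-4-yl]carbonyl}-5-methylhex-4-enoate
Product: 15 methyl 2-[7-(benzyloxy)-3-methyl-1-oxo-1H-pyrano[4,3-b]benzofuran-4-yl]-6,6-dimethyl-5,6-dihydro-4H-pyran-3-carboxylate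
Conditions: Amberlyst 15 (sulfonic acid resin), CH2Cl2, rt → 40 °C
Reagents that add atoms: none
Why: Acid-catalysed Markovnikov cycloetherification (intramolecular hydroalkoxylation): protonation of the trisubstituted alkene gives the tertiary cation, the ketone oxygen captures it in a six-membered transition state, and loss of the α-proton gives the enol ether conjugated with the ester. The ketone oxygen is part of a vinylogous ester through the pyranone enol ether and should be more nucleophilic than the ester carbonyl; a heterogeneous sulfonic acid near ambient temperature should leave the benzyl ether and the enol lactone intact.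

Step 8
Reactants: 15 methyl 2-[7-(benzyloxy)-3-methyl-1-oxo-1H-pyrano[4,3-b]benzofuran-4-yl]-6,6-dimethyl-5,6-dihydro-4H-pyran-3-carboxylate
Product: 17 9-(benzyloxy)-3-hydroxycoumestan with the 2,2-dimethyl-3,4-dihydro-2H-pyran ring E fused at C1 (O) and C2 (CH2), via cyclohexadienone tautomer 16 (not isolated)
Conditions: LDA (2.5 equiv), THF, −78 → 0 °C (15 added to the base); aq. NH4Cl
Reagents that add atoms: none
Why: Proposed new method: LDA should remove a proton from the pyranone methyl group, which is acidified through the C4a=C11b and C11a=C6a double bonds by the lactone carbonyl, to give a lithium trienolate whose terminal carbon adds to the ester carbonyl on the neighbouring dihydropyran; collapse of the tetrahedral intermediate with loss of methoxide gives dienone 16, which the excess base deprotonates at once, so that phenol 17 appears after the quench. The closest known reaction types are the Claisen acylation of lateral carbanions of 6-methyl-2-pyranones and 2-methylchromones by esters and the LDA-induced closure of 2'-methylbiaryl-2-carboxamides to 9-phenanthrols, which has the same geometry across a hindered axis. Ring A closes in the 6-exo-trig mode (C3–C4 bond formed, carbonyl oxygen outside the ring). No stereocentre is created, and the sp3 carbon C4 of 16 is lost on enolization. The step needs site-selective deprotonation: the only other sp3 C–H next to a π system, the dihydropyran C4 methylene, is cross-conjugated with the ester and its anion would place charge on the oxygen-bearing enol ether carbon, and the benzylic ether protons are not removed by a lithium amide at −78 °C. It also needs proton abstraction to win over addition to the lactone, which the bulk of LDA provides. More than two equivalents of base are required because 16 and 17 are more acidic than the methyl group. Aromatization makes the sequence irreversible.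

Step 9
Reactants: 17 9-(benzyloxy)-3-hydroxycoumestan with ring E fused at C1 (O) and C2 (CH2)
Product: 18 9-(benzyloxy)-3-methoxycoumestan with the 2,2-dimethyl-3,4-dihydro-2H-pyran ring E fused at C1 (O) and C2 (CH2)
Conditions: MeI, K2CO3, acetone, reflux
Reagents that add atoms: iodomethane, IC
Why: Williamson O-methylation of the only free phenol; K2CO3 in acetone is too weakly nucleophilic to open the lactone.

Step 10
Reactants: 18 9-(benzyloxy)-3-methoxycoumestan with ring E fused at C1 (O) and C2 (CH2)
Product: 19 9-hydroxy-3-methoxycoumestan with the 2,2-dimethyl-3,4-dihydro-2H-pyran ring E fused at C1 (O) and C2 (CH2) (CNP0304440.0)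
Conditions: H2 (1 atm), 10% Pd/C, EtOAc–THF, rt
Reagents that add atoms: none
Why: Catalytic hydrogenolysis of the benzyl aryl ether; the coumestan π system, the methyl ether and the tertiary alkyl aryl ether of ring E should be inert under one atmosphere of hydrogen.

## Compound list

1 | 4-(benzyloxy)-2-hydroxybenzaldehyde | O=Cc1ccc(OCc2ccccc2)cc1O | starting material
2 | ethyl diazoacetate | CCOC(=O)C=[N+]=[N-] | starting material
3 | ethyl 6-(benzyloxy)-2-hydroxy-2,3-dihydrobenzofuran-3-carboxylate (lactol, mixture of diastereomers, formed in the flask) | CCOC(=O)C1C(O)Oc2cc(OCc3ccccc3)ccc12 | intermediate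
4 | ethyl 6-(benzyloxy)benzofuran-3-carboxylate | CCOC(=O)c1coc2cc(OCc3ccccc3)ccc12 | intermediate
5 | ethyl 6-(benzyloxy)-2-(chloromagnesio)benzofuran-3-carboxylate (LiCl complex, formed in the flask) | CCOC(=O)c1c([Mg]Cl)oc2cc(OCc3ccccc3)ccc12 | intermediate
6 | ethyl 6-(benzyloxy)-2-iodobenzofuran-3-carboxylate | CCOC(=O)c1c(I)oc2cc(OCc3ccccc3)ccc12 | intermediate
7 | propyne | CC#C | starting material
8 | ethyl 6-(benzyloxy)-2-(prop-1-yn-1-yl)benzofuran-3-carboxylate | CCOC(=O)c1c(C#CC)oc2cc(OCc3ccccc3)ccc12 | intermediate
9 | 7-(benzyloxy)-4-iodo-3-methyl-1H-pyrano[4,3-b]benzofuran-1-one | Cc1oc(=O)c2c3ccc(OCc4ccccc4)cc3oc2c1I | intermediate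
10 | potassium methyl malonate (potassium 3-methoxy-3-oxopropanoate) | COC(=O)CC(=O)[O-].[K+] | starting material
11 | 2-{[7-(benzyloxy)-3-methyl-1-oxo-1H-pyrano[4,3-b]benzofuran-4-yl]carbonyl}-3-methoxy-3-oxopropanoic acid (racemic, present as its magnesium salt, formed in the flask) | Cc1oc(=O)c2c3ccc(OCc4ccccc4)cc3oc2c1C(=O)C(C(=O)O)C(=O)OC | intermediate
12 | methyl 3-[7-(benzyloxy)-3-methyl-1-oxo-1H-pyrano[4,3-b]benzofuran-4-yl]-3-oxopropanoate | Cc1oc(=O)c2c3ccc(OCc4ccccc4)cc3oc2c1C(=O)CC(=O)OC | intermediate
13 | prenyl bromide (1-bromo-3-methylbut-2-ene) | CC(C)=CCBr | starting material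
14 | methyl 2-{[7-(benzyloxy)-3-methyl-1-oxo-1H-pyrano[4,3-b]benzofuran-4-yl]carbonyl}-5-methylhex-4-enoate (racemic) | Cc1oc(=O)c2c3ccc(OCc4ccccc4)cc3oc2c1C(=O)C(CC=C(C)C)C(=O)OC | intermediate
15 | methyl 2-[7-(benzyloxy)-3-methyl-1-oxo-1H-pyrano[4,3-b]benzofuran-4-yl]-6,6-dimethyl-5,6-dihydro-4H-pyran-3-carboxylate | Cc1oc(=O)c2c3ccc(OCc4ccccc4)cc3oc2c1C1=C(C(=O)OC)CCC(C)(C)O1 | intermediate
16 | 3-oxo-3,4-dihydro keto tautomer of 17 (ring A as cyclohexadienone, C4 as CH2, formed in the flask) | O=C1CC2=C(C3=C1CCC(C)(C)O3)c1oc3cc(OCc4ccccc4)ccc3c1C(=O)O2 | intermediate
17 | 9-(benzyloxy)-3-hydroxycoumestan with the 2,2-dimethyl-3,4-dihydro-2H-pyran ring E fused at C1 (O) and C2 (CH2) | Oc1cc2oc(=O)c3c4ccc(OCc5ccccc5)cc4oc3c2c2c1CCC(C)(C)O2 | intermediate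
18 | 9-(benzyloxy)-3-methoxycoumestan with the 2,2-dimethyl-3,4-dihydro-2H-pyran ring E fused at C1 (O) and C2 (CH2) | COc1cc2oc(=O)c3c4ccc(OCc5ccccc5)cc4oc3c2c2c1CCC(C)(C)O2 | intermediate
19 | 9-hydroxy-3-methoxycoumestan with the 2,2-dimethyl-3,4-dihydro-2H-pyran ring E fused at C1 (O) and C2 (CH2), CNP0304440.0 (achiral) | COc1cc2oc(=O)c3c4ccc(O)cc4oc3c2c2c1CCC(C)(C)O2 | target

## Step count and least certain steps

Total: 10 steps. Longest linear sequence: 10 steps (1 → 19); 2, 7, 10 and 13 enter as commercial reagents.

Step 8 (key step, the one step without direct precedent). Addition of the amide base or of the liberated lithium methoxide to the lactone carbonyl may outrun lateral deprotonation. The trienolate may also fail to reach the ester if the two rings stay twisted about the C11b–C1 bond, and conversion would stop early if less than two equivalents of base remain active. Fallback: set out from 15 and close the ring under thermodynamic control through the ring-opened form. NaOMe in MeOH should open the enol lactone to methyl 6-(benzyloxy)-2-{1-[3-(methoxycarbonyl)-6,6-dimethyl-5,6-dihydro-4H-pyran-2-yl]-2-oxopropyl}benzofuran-3-carboxylate F1 (racemic). On heating with NaOMe in MeOH, or with t-BuOK in THF after isolation, the methyl ketone enolate of F1 should undergo a classical Dieckmann-type Claisen condensation with the dihydropyran ester. The resulting cyclohexenedione should aromatize to the resorcinol, and the C4a phenoxide should close the lactone on the benzofuran ester again, which returns the route at 17. Alkoxide opening of enol lactones, ketone–ester Claisen cyclization to resorcinols and phenol–ester lactonization are all known reaction types.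

Step 5. CO insertion and acyl transfer at the doubly flanked vinyl–palladium centre may be slow, which would lead to protodeiodination or direct coupling, and the nucleophile or the amine may attack the pyranone once it carries the acyl group. Fallback: set out from 9 and build the keto ester stepwise without palladium. Iodine–magnesium exchange with i-PrMgCl·LiCl (THF, −40 °C) should give the 4-chloromagnesio pyranone F2, and carboxylation with CO2 should give 7-(benzyloxy)-3-methyl-1-oxo-1H-pyrano[4,3-b]benzofuran-4-carboxylic acid F3. Activation with 1,1'-carbonyldiimidazole gives the acyl imidazole F4, and Masamune–Brooks homologation with Mg(O2CCH2CO2Me)2 passes through 11 and returns at 12.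

Step 4. Partial 5-exo-dig closure and electrophilic iodination of the benzyloxy-activated ring would erode the yield of the 6-endo product. Fallback: set out from 6 and fix the ring size by connectivity, replacing steps 3 and 4. CuI-catalysed arylation of pentane-2,4-dione (K3PO4, DMSO, 90 °C) with retro-Claisen loss of acetate should give ethyl 6-(benzyloxy)-2-(2-oxopropyl)benzofuran-3-carboxylate F5. Enol lactonization (p-toluenesulfonic acid, toluene, reflux, loss of ethanol) can only give the six-membered 7-(benzyloxy)-3-methyl-1H-pyrano[4,3-b]benzofuran-1-one F6. N-Iodosuccinimide in MeCN should then iodinate the nucleophilic enol ether carbon C4, which returns the route at 9.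

Step 7. The acid may cleave the benzyl ether, or the tertiary cation may be captured by the ester carbonyl (leading to a δ-lactone after demethylation) in place of the ketone oxygen. Fallback: set out from 12 and form ring E by cycloaddition without acid, bypassing 14. Knoevenagel condensation with paraformaldehyde (piperidinium acetate cat.) should give methyl 2-{[7-(benzyloxy)-3-methyl-1-oxo-1H-pyrano[4,3-b]benzofuran-4-yl]carbonyl}prop-2-enoate F7. Trapped in the same flask by 2-methylpropene in an inverse-electron-demand hetero-Diels–Alder reaction (sealed tube, 80 °C), with the oxygen bonding to the more substituted alkene carbon, F7 should give 15 directly.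

Step 1. Acidolysis of the aryl benzyl ether during the H2SO4 dehydration would lower the yield and give the free phenol. Fallback: set out from 3, isolated by neutral work-up after the HBF4 stage, and dehydrate under basic conditions. MsCl and Et3N (CH2Cl2, 0 °C) should give ethyl 6-(benzyloxy)-2-[(methylsulfonyl)oxy]-2,3-dihydrobenzofuran-3-carboxylate F8. F8 should lose methanesulfonate by E1cB elimination, the C3–H being α to the ester, and return the route at 4.

## Further compounds

F1 | step 8 | methyl 6-(benzyloxy)-2-{1-[3-(methoxycarbonyl)-6,6-dimethyl-5,6-dihydro-4H-pyran-2-yl]-2-oxopropyl}benzofuran-3-carboxylate (racemic) | COC(=O)c1c(C(C(C)=O)C2=C(C(=O)OC)CCC(C)(C)O2)oc2cc(OCc3ccccc3)ccc12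
F2 | step 5 | 7-(benzyloxy)-4-(chloromagnesio)-3-methyl-1H-pyrano[4,3-b]benzofuran-1-one | Cc1oc(=O)c2c3ccc(OCc4ccccc4)cc3oc2c1[Mg]Cl
F3 | step 5 | 7-(benzyloxy)-3-methyl-1-oxo-1H-pyrano[4,3-b]benzofuran-4-carboxylic acid | Cc1oc(=O)c2c3ccc(OCc4ccccc4)cc3oc2c1C(=O)O
F4 | step 5 | 7-(benzyloxy)-4-(1H-imidazol-1-ylcarbonyl)-3-methyl-1H-pyrano[4,3-b]benzofuran-1-one | Cc1oc(=O)c2c3ccc(OCc4ccccc4)cc3oc2c1C(=O)n1ccnc1
F5 | step 4 | ethyl 6-(benzyloxy)-2-(2-oxopropyl)benzofuran-3-carboxylate | CCOC(=O)c1c(CC(C)=O)oc2cc(OCc3ccccc3)ccc12
F6 | step 4 | 7-(benzyloxy)-3-methyl-1H-pyrano[4,3-b]benzofuran-1-one | Cc1cc2oc3cc(OCc4ccccc4)ccc3c2c(=O)o1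
F7 | step 7 | methyl 2-{[7-(benzyloxy)-3-methyl-1-oxo-1H-pyrano[4,3-b]benzofuran-4-yl]carbonyl}prop-2-enoate | Cc1oc(=O)c2c3ccc(OCc4ccccc4)cc3oc2c1C(=O)C(=C)C(=O)OC
F8 | step 1 | ethyl 6-(benzyloxy)-2-[(methylsulfonyl)oxy]-2,3-dihydrobenzofuran-3-carboxylate (mixture of diastereomers) | CCOC(=O)C1C(OS(C)(=O)=O)Oc2cc(OCc3ccccc3)ccc12
A1 | alternative 1 | cis-fused 9-(benzyloxy)-3-methoxypterocarpan with ring E fused at C1 (O) and C2 (CH2) (racemic, one enantiomer drawn) | COc1cc2OC[C@H]3c4ccc(OCc5ccccc5)cc4O[C@H]3c2c2OC(C)(C)CCc12
A2 | alternative 1 | 7-methoxy-2H-chromene with the 2,2-dimethyl-3,4-dihydro-2H-pyran ring fused at C5 (O) and C6 (CH2) | COc1cc2OCC=Cc2c2OC(C)(C)CCc12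
A3 | alternative 1 | 5-(benzyloxy)-2-iodophenol | Oc1cc(OCc2ccccc2)ccc1I
A4 | alternative 2 | methyl 6-(benzyloxy)-2-[7-(benzyloxy)-5-methoxy-2,2-dimethylchroman-8-yl]-4,5-dihydrobenzofuran-3-carboxylate | COC(=O)c1c(-c2c(OCc3ccccc3)cc(OC)c3CCC(C)(C)Oc23)oc2C=C(OCc3ccccc3)CCc12
A5 | alternative 2 | methyl 3-[7-(benzyloxy)-5-methoxy-2,2-dimethylchroman-8-yl]-2-[4-(benzyloxy)-2-oxocyclohex-3-en-1-yl]-3-oxopropanoate (mixture of diastereomers) | COC(=O)C(C1CCC(OCc2ccccc2)=CC1=O)C(=O)c1c(OCc2ccccc2)cc(OC)c2CCC(C)(C)Oc12
A6 | alternative 3 | 9-O-acetyl derivative of 19 | COc1cc2oc(=O)c3c4ccc(OC(C)=O)cc4oc3c2c2c1CCC(C)(C)O2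
A7 | alternative 3 | 6-acetoxy-2-(5-methoxy-2,2-dimethylchroman-8-yl)benzofuran-3-carboxylic acid | COc1ccc(-c2oc3cc(OC(C)=O)ccc3c2C(=O)O)c2OC(C)(C)CCc12
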